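**Retrosynthetic overview**

- Pyran ring (closed last): the C3=C4 bond of the 2H-chromene is cut by ring-closing metathesis to a styrene/vinyl pair; the aryl–O–C2 bond is cut by palladium-catalysed asymmetric allylic etherification of a (Z)-allylic carbonate with symmetric 2-vinyl-4,5,6-trimethoxyresorcinol, which sets chromene C2.
- Side chain: the allylic carbonate comes from B-alkyl Suzuki coupling of the vinyl group of a 5-ethenyl-1,5,6-trimethylcyclohexene with (Z)-3-iodobut-2-en-1-ol.
- Carbocycle (closed first, key step): the ring C(CH3)=CH bond is cut to an acyclic methyl ketone whose C=O and CH=C(CH3)2 terminus are joined by carbonyl–olefin metathesis with loss of acetone.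
- The ketone comes in two steps from geranyl propionate: an enantioselective Ireland–Claisen rearrangement sets the quaternary ring carbon and its CH(CH3) neighbour together, then MeLi makes the ketone.
- Enabling feature: numbering the cyclohexene C1′ (quaternary) to C6′, its only double bond C3′(CH3)=C4′H is trisubstituted and lies between the C2′ methine and C5′H2; C3′ therefore maps onto a methyl ketone and C4′ onto the alkene CH of a prenyl terminus, held close by the fully substituted C1′/C2′ pair.

Key step: step 3

Assumption: the absolute sense of induction of the two reagent-controlled steps (the (R,R)-bromoborane in step 1 and the (S,S)-ligand in step 11) is taken by analogy with simpler substrates; if either sense proves opposite, the mirror-image reagent is used and nothing else changes.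

Step 1
Reactants: 1 geranyl propionate ((2E)-3,7-dimethylocta-2,6-dien-1-yl propanoate)
Product: 4 (2S,3S)-3-ethenyl-2,3,7-trimethyloct-6-enoic acid, via E(O)-boron ketene acetal 2 (not isolated), via boron carboxylate 3 (not isolated)
Conditions: preformed (R,R)-bromoborane [ArSO2N–CHPh–CHPh–NSO2Ar]B–Br (Ar = 3,5-(CF3)2C6H3; 1.1 equiv), Et3N, toluene/hexane, −78 °C (E(O)-enolate conditions); then −20 → 4 °C; aq work-up
Reagents that add atoms: none
Why: Ireland–Claisen rearrangement: the boron ketene acetal with the methyl group cis to the allyloxy oxygen rearranges through a chair transition state in which the (E)-alkene keeps its long chain equatorial, which fixes the relative configuration of the new CH(CH3) and quaternary centres as (2S*,3S*), while the C2-symmetric bis-sulfonamide on boron blocks one face of the enolate and so sets both absolute configurations.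

Step 2
Reactants: 4 (2S,3S)-3-ethenyl-2,3,7-trimethyloct-6-enoic acid
Product: 6 (3S,4S)-4-ethenyl-3,4,8-trimethylnon-7-en-2-one, via dilithium gem-diolate 5 (not isolated)
Conditions: MeLi (3 equiv), Et2O, 0 °C → rt; then poured into ice-water
Reagents that add atoms: methyllithium, [Li]C
Why: Conversion of a carboxylic acid into a methyl ketone with MeLi: the lithium carboxylate takes up one further equivalent to give the stable dilithium gem-diolate, which collapses to the ketone only on hydrolysis, so that no stereocentre is formed and the CH(CH3) centre is never present as an enolisable ketone next to base.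

Step 3
Reactants: 6 (3S,4S)-4-ethenyl-3,4,8-trimethylnon-7-en-2-one
Product: 8 (5S,6R)-5-ethenyl-1,5,6-trimethylcyclohex-1-ene, via cis-fused oxetane 7 (not isolated)
Conditions: FeCl3 (10 mol%), ClCH2CH2Cl, rt
Reagents that add atoms: none
Why: Proposed new method: FeCl3 activates the methyl ketone of 6 as a strongly electrophilic ferric chloride–carbonyl complex, the trisubstituted C=C attacks the carbonyl carbon through its CH carbon while the tertiary cation developing at the C(CH3)2 terminus is captured by the carbonyl oxygen in an asynchronous [2+2] to oxetane 7, and retro-[2+2] of 7 in the other sense expels acetone and leaves the ring C=C; the closest known reaction type is the FeCl3-catalysed ring-closing carbonyl–olefin metathesis, which has close precedent for aryl ketones closing cyclohexenes and for aliphatic ketones closing cyclopentenes, but not for an aliphatic methyl ketone closing a six-membered ring. The carbocycle closes in a 6-exo-trig mode at the carbonyl carbon, with the C=O oxygen and the C(CH3)2 carbon both outside the new ring, so that a cis-fused 7-oxabicyclo[4.2.0]octane is the only unstrained oxetane. The step creates no lasting stereocentre, since the two oxetane carbons either become sp2 or leave as acetone, and the two stereocentres of 6 should be carried through because the aprotic Lewis acid at room temperature is not expected to enolise the α-carbon. The step needs chemoselectivity for the prenyl-type alkene over the vinyl group, which is secured because only the gem-dimethyl terminus can carry tertiary cation character and the vinyl group could only close a four-membered ring or form a secondary cation. It also needs metathesis to win over the carbonyl-ene pathway, which the quaternary ring carbon and its CH(CH3) neighbour favour by holding ketone and alkene together (gem-dialkyl effect) and which the loss of volatile acetone makes irreversible.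

Step 4
Reactants: 9 but-2-yn-1-ol
Product: 11 (2Z)-3-iodobut-2-en-1-ol, via cyclic vinylalanate 10 (not isolated)
Conditions: NaAlH2(OCH2CH2OMe)2, THF, 0 °C → rt; then I2, −78 → 0 °C
Reagents that add atoms: iodine, II
Why: Alkoxide-directed trans-hydroalumination of the propargylic alcohol places aluminium on C3 in a five-membered alanate, and iodinolysis of the C–Al bond with retention gives the (Z)-vinyl iodide; no stereocentre is formed.

Step 5
Reactants: 8 (5S,6R)-5-ethenyl-1,5,6-trimethylcyclohex-1-ene; 11 (2Z)-3-iodobut-2-en-1-ol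
Product: 13 (2Z)-3-methyl-5-[(1S,2S)-1,2,3-trimethylcyclohex-3-en-1-yl]pent-2-en-1-ol, via B-alkyl-9-BBN borane 12 (not isolated)
Conditions: 9-BBN (1.2 equiv), THF, rt → 50 °C; then 11, Pd(dppf)Cl2 (5 mol%), AsPh3, Cs2CO3, DMF/H2O, rt
Reagents that add atoms: none
Why: Hydroboration with 9-BBN is anti-Markovnikov and takes only the monosubstituted vinyl group (the trisubstituted ring alkene is far slower), and the B-alkyl Suzuki–Miyaura coupling then joins the primary alkyl group to the vinyl iodide with retention of the (Z)-geometry, no stereocentre being formed or touched.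

Step 6
Reactants: 13 (2Z)-3-methyl-5-[(1S,2S)-1,2,3-trimethylcyclohex-3-en-1-yl]pent-2-en-1-ol
Product: 14 methyl (2Z)-3-methyl-5-[(1S,2S)-1,2,3-trimethylcyclohex-3-en-1-yl]pent-2-en-1-yl carbonate
Conditions: ClCO2Me, pyridine, CH2Cl2, 0 °C
Reagents that add atoms: methyl chloroformate, COC(=O)Cl
Why: Acylation of the primary allylic alcohol with a chloroformate gives the methyl carbonate that serves as the ionisable leaving group in the allylic etherification; no stereocentre is involved.

Step 7
Reactants: 15 1,2,3-trimethoxybenzene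
Product: 16 1,5-dibromo-2,3,4-trimethoxybenzene
Conditions: Br2 (2.1 equiv), CH2Cl2, 0 °C → rt
Reagents that add atoms: bromine, BrBr
Why: Electrophilic aromatic bromination: each outer methoxy group directs one bromine to its free ortho position, which is also para to the other outer methoxy group, so the symmetric dibromide should form.

Step 8
Reactants: 16 1,5-dibromo-2,3,4-trimethoxybenzene
Product: 17 4,5,6-trimethoxybenzene-1,3-diol
Conditions: Pd2(dba)3 (2 mol%), tBuXPhos (8 mol%), KOH, 1,4-dioxane/H2O, 100 °C; then aq HCl (under argon)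
Reagents that add atoms: potassium hydroxide, [K+].[OH-]
Why: Palladium-catalysed hydroxylation of aryl bromides (C–O cross-coupling with hydroxide and a bulky biarylphosphine) should replace both bromine atoms by hydroxyl groups without touching the methyl ethers.

Step 9
Reactants: 17 4,5,6-trimethoxybenzene-1,3-diol
Product: 19 2,6-dihydroxy-3,4,5-trimethoxybenzaldehyde, via aryl iminium chloride 18 (not isolated)
Conditions: POCl3, DMF, MeCN, 0 °C → rt; then H2O, 50 °C
Reagents that add atoms: N,N-dimethylformamide, CN(C)C=O; water, O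
Why: Vilsmeier–Haack formylation of an electron-rich arene can only take place at the single unsubstituted ring carbon, which lies between the two hydroxyl groups, and hydrolysis of the iminium salt releases the aldehyde.

Step 10
Reactants: 19 2,6-dihydroxy-3,4,5-trimethoxybenzaldehyde
Product: 20 2-ethenyl-4,5,6-trimethoxybenzene-1,3-diol
Conditions: Ph3PCH3Br, KOtBu (3.5 equiv each), THF, 0 °C → rt; aq NH4Cl; used at once
Reagents that add atoms: methyltriphenylphosphonium bromide, C[P+](c1ccccc1)(c1ccccc1)c1ccccc1.[Br-]
Why: Wittig methylenation with an excess of the non-stabilised ylide tolerates the two phenoxide groups and turns the aldehyde into the styrene that is needed as one alkene partner of the final ring closure.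

Step 11
Reactants: 14 methyl (2Z)-3-methyl-5-[(1S,2S)-1,2,3-trimethylcyclohex-3-en-1-yl]pent-2-en-1-yl carbonate; 20 2-ethenyl-4,5,6-trimethoxybenzene-1,3-diol (2 equiv)
Product: 21 2-ethenyl-4,5,6-trimethoxy-3-({(3R)-3-methyl-5-[(1S,2S)-1,2,3-trimethylcyclohex-3-en-1-yl]pent-1-en-3-yl}oxy)phenol
Conditions: Pd2(dba)3·CHCl3 (2.5 mol%), (S,S)-DACH-phenyl ligand N,N′-[(1S,2S)-cyclohexane-1,2-diyl]bis[2-(diphenylphosphanyl)benzamide] (7.5 mol%), CH2Cl2, rt
Reagents that add atoms: none
Why: Palladium-catalysed asymmetric allylic alkylation of a phenol (Tsuji–Trost type): ionisation of the carbonate gives a π-allylpalladium complex, the phenoxide attacks its more substituted terminus inside the chiral pocket of the ligand and so sets the (R)-configured tertiary ether carbon, and the twofold excess of the symmetric diol should hold back double alkylation.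

Step 12
Reactants: 21 2-ethenyl-4,5,6-trimethoxy-3-({(3R)-3-methyl-5-[(1S,2S)-1,2,3-trimethylcyclohex-3-en-1-yl]pent-1-en-3-yl}oxy)phenol
Product: 22 (2R)-6,7,8-trimethoxy-2-methyl-2-{2-[(1S,2S)-1,2,3-trimethylcyclohex-3-en-1-yl]ethyl}-2H-chromen-5-ol
Conditions: second-generation Grubbs catalyst (H2IMes)(PCy3)Cl2Ru=CHPh (5 mol%), CH2Cl2, 40 °C
Reagents that add atoms: none
Why: Ring-closing metathesis of the styrene with the vinyl group on the tertiary ether carbon closes the six-membered pyran ring with loss of ethylene, and neither the trisubstituted ring alkene nor the three stereocentres can react with the ruthenium carbene.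

**Compound list**

1 | geranyl propionate, (2E)-3,7-dimethylocta-2,6-dien-1-yl propanoate | CCC(=O)OC/C=C(\C)CCC=C(C)C | starting material
2 | boron ketene acetal of 1 (not isolated): (4R,5R)-1,3-bis{[3,5-bis(trifluoromethyl)phenyl]sulfonyl}-2-[((1Z)-1-{[(2E)-3,7-dimethylocta-2,6-dien-1-yl]oxy}prop-1-en-1-yl)oxy]-4,5-diphenyl-1,3,2-diazaborolidine, methyl cis to the allyloxy oxygen | C/C=C(\OC/C=C(\C)CCC=C(C)C)OB1N(S(=O)(=O)c2cc(cc(c2)C(F)(F)F)C(F)(F)F)[C@H](c2ccccc2)[C@@H](c2ccccc2)N1S(=O)(=O)c2cc(cc(c2)C(F)(F)F)C(F)(F)F | intermediate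
3 | boron carboxylate (not isolated): (4R,5R)-1,3-bis{[3,5-bis(trifluoromethyl)phenyl]sulfonyl}-4,5-diphenyl-1,3,2-diazaborolidin-2-yl (2S,3S)-3-ethenyl-2,3,7-trimethyloct-6-enoate | C=C[C@](C)(CCC=C(C)C)[C@H](C)C(=O)OB1N(S(=O)(=O)c2cc(cc(c2)C(F)(F)F)C(F)(F)F)[C@H](c2ccccc2)[C@@H](c2ccccc2)N1S(=O)(=O)c2cc(cc(c2)C(F)(F)F)C(F)(F)F | intermediate
4 | (2S,3S)-3-ethenyl-2,3,7-trimethyloct-6-enoic acid | C=C[C@](C)(CCC=C(C)C)[C@H](C)C(=O)O | intermediate
5 | dilithium (3S,4S)-4-ethenyl-3,4,8-trimethylnon-7-ene-2,2-diolate (not isolated) | C=C[C@](C)(CCC=C(C)C)[C@H](C)C(C)([O-])[O-].[Li+].[Li+] | intermediate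
6 | (3S,4S)-4-ethenyl-3,4,8-trimethylnon-7-en-2-one | C=C[C@](C)(CCC=C(C)C)[C@H](C)C(C)=O | intermediate
7 | 4-ethenyl-4,5,6,8,8-pentamethyl-7-oxabicyclo[4.2.0]octane (not isolated; C4 and C5 as in 6, cis ring fusion, the two fusion centres transient) | C=C[C@]1(C)CCC2C(C)(C)OC2(C)[C@H]1C | intermediate
8 | (5S,6R)-5-ethenyl-1,5,6-trimethylcyclohex-1-ene (the 5- and 6-methyl groups cis) | C=C[C@]1(C)CCC=C(C)[C@H]1C | intermediate
9 | but-2-yn-1-ol | CC#CCO | starting material
10 | sodium 2,2-bis(2-methoxyethoxy)-3-methyl-2,5-dihydro-1,2-oxaluminol-2-uide (not isolated) | CC1=CCO[Al-]1(OCCOC)OCCOC.[Na+] | intermediate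
11 | (2Z)-3-iodobut-2-en-1-ol | OC/C=C(/C)I | intermediate
12 | 9-{2-[(1R,2S)-1,2,3-trimethylcyclohex-3-en-1-yl]ethyl}-9-borabicyclo[3.3.1]nonane (not isolated; same spatial arrangement as in 8) | B1(CC[C@]2(C)CCC=C(C)[C@H]2C)C2CCCC1CCC2 | intermediate
13 | (2Z)-3-methyl-5-[(1S,2S)-1,2,3-trimethylcyclohex-3-en-1-yl]pent-2-en-1-ol | OC/C=C(/C)CC[C@]1(C)CCC=C(C)[C@H]1C | intermediate
14 | methyl (2Z)-3-methyl-5-[(1S,2S)-1,2,3-trimethylcyclohex-3-en-1-yl]pent-2-en-1-yl carbonate | COC(=O)OC/C=C(/C)CC[C@]1(C)CCC=C(C)[C@H]1C | intermediate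
15 | 1,2,3-trimethoxybenzene | COc1cccc(OC)c1OC | starting material
16 | 1,5-dibromo-2,3,4-trimethoxybenzene | COc1c(Br)cc(Br)c(OC)c1OC | intermediate
17 | 4,5,6-trimethoxybenzene-1,3-diol | COc1c(O)cc(O)c(OC)c1OC | intermediate
18 | [(2,6-dihydroxy-3,4,5-trimethoxyphenyl)methylidene]dimethylammonium chloride (not isolated) | C[N+](C)=Cc1c(O)c(OC)c(OC)c(OC)c1O.[Cl-] | intermediate
19 | 2,6-dihydroxy-3,4,5-trimethoxybenzaldehyde | O=Cc1c(O)c(OC)c(OC)c(OC)c1O | intermediate
20 | 2-ethenyl-4,5,6-trimethoxybenzene-1,3-diol | C=Cc1c(O)c(OC)c(OC)c(OC)c1O | intermediate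
21 | 2-ethenyl-4,5,6-trimethoxy-3-({(3R)-3-methyl-5-[(1S,2S)-1,2,3-trimethylcyclohex-3-en-1-yl]pent-1-en-3-yl}oxy)phenol | COc1c(O)c(C=C)c(c(OC)c1OC)O[C@](C)(CC[C@]1(C)CCC=C(C)[C@H]1C)C=C | intermediate
22 | (2R)-6,7,8-trimethoxy-2-methyl-2-{2-[(1S,2S)-1,2,3-trimethylcyclohex-3-en-1-yl]ethyl}-2H-chromen-5-ol | COc1c(O)c2c(c(OC)c1OC)O[C@](C)(CC[C@]1(C)CCC=C(C)[C@H]1C)C=C2 | target

Total step count: 12.
Longest linear sequence: 7 steps (steps 1, 2, 3, 5, 6, 11, 12, from geranyl propionate 1).

**Steps most likely to fail**

Step 3 (bears the label). Proton loss from the tertiary cation may outrun oxetane closure, diverting the reaction into the carbonyl-ene (Prins) manifold. The released acetone may also bind and slow the catalyst, and the Lewis acid may epimerise the α-carbon or shift the new double bond. The fallback replaces the metathesis by an intramolecular McMurry coupling (known chemistry), sets out from 6 and comes back at 8. The trisubstituted alkene of 6 is epoxidised chemoselectively (mCPBA, NaHCO3, CH2Cl2, 0 °C) to (3S,4S)-4-[2-(3,3-dimethyloxiran-2-yl)ethyl]-3,4-dimethylhex-5-en-2-one F1. Cleavage of the epoxide with H5IO6 (THF/H2O, 0 °C) then gives (4S,5S)-4-ethenyl-4,5-dimethyl-6-oxoheptanal F2. Slow addition of F2 to low-valent titanium (TiCl3(DME)1.5, Zn–Cu couple, DME, reflux) couples the aldehyde and ketone carbons reductively into the same ring C=C bond and gives 8; the vinyl group is inert throughout.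

Step 11. Attack of the doubly ortho-substituted phenoxide at the tertiary allyl terminus may be slowed by crowding, so that linear ether formation, re-ionisation of the product ether with erosion of regio- and enantioselectivity, or double alkylation take over. The fallback moves the carbon–carbon bond formation on the arene behind the etherification, sets out from 14 and 17 and comes back at 21. The same palladium/ligand system is used with the less hindered diol 17 (2 equiv), whose reacting hydroxyl has one free ortho position, to give 4,5,6-trimethoxy-3-({(3R)-3-methyl-5-[(1S,2S)-1,2,3-trimethylcyclohex-3-en-1-yl]pent-1-en-3-yl}oxy)phenol F3. Magnesium-mediated ortho-formylation (MgCl2, Et3N, paraformaldehyde, MeCN, reflux) at the only free ring carbon gives 2-hydroxy-3,4,5-trimethoxy-6-({(3R)-3-methyl-5-[(1S,2S)-1,2,3-trimethylcyclohex-3-en-1-yl]pent-1-en-3-yl}oxy)benzaldehyde F4. Wittig methylenation of F4 (Ph3PCH3Br, KOtBu, THF) gives 21.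

Step 1. The boron ketene acetal of a trisubstituted allyl ester may rearrange only slowly, enolate geometry may be controlled incompletely (lowering the diastereoselectivity at the CH(CH3) centre), and facial selectivity may be moderate. The fallback replaces reagent control by resolution, sets out from 1 and comes back at 4. The classical Ireland–Claisen rearrangement (LiN(iPr)2, THF, −78 °C; Me3SiCl; then rt) runs through trimethylsilyl ketene acetal (1E)-1-{[(2E)-3,7-dimethylocta-2,6-dien-1-yl]oxy}-1-(trimethylsilyloxy)prop-1-ene F5 and racemic trimethylsilyl (2S*,3S*)-3-ethenyl-2,3,7-trimethyloct-6-enoate F6. Hydrolysis gives the racemic acid with the same relative configuration, that is 4 together with (2R,3R)-3-ethenyl-2,3,7-trimethyloct-6-enoic acid F7. Crystallisation of 1-phenylethylammonium (2S,3S)-3-ethenyl-2,3,7-trimethyloct-6-enoate F8 (the amine enantiomer being chosen by trial) and acidification return 4.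

**Further compounds**

F1 | step 3 | (3S,4S)-4-[2-(3,3-dimethyloxiran-2-yl)ethyl]-3,4-dimethylhex-5-en-2-one (epoxide carbon as a mixture) | C=C[C@](C)(CCC1OC1(C)C)[C@H](C)C(C)=O
F2 | step 3 | (4S,5S)-4-ethenyl-4,5-dimethyl-6-oxoheptanal | C=C[C@](C)(CCC=O)[C@H](C)C(C)=O
F3 | step 11 | 4,5,6-trimethoxy-3-({(3R)-3-methyl-5-[(1S,2S)-1,2,3-trimethylcyclohex-3-en-1-yl]pent-1-en-3-yl}oxy)phenol | COc1c(O)cc(c(OC)c1OC)O[C@](C)(CC[C@]1(C)CCC=C(C)[C@H]1C)C=C
F4 | step 11 | 2-hydroxy-3,4,5-trimethoxy-6-({(3R)-3-methyl-5-[(1S,2S)-1,2,3-trimethylcyclohex-3-en-1-yl]pent-1-en-3-yl}oxy)benzaldehyde | COc1c(O)c(C=O)c(c(OC)c1OC)O[C@](C)(CC[C@]1(C)CCC=C(C)[C@H]1C)C=C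
F5 | step 1 | (1E)-1-{[(2E)-3,7-dimethylocta-2,6-dien-1-yl]oxy}-1-(trimethylsilyloxy)prop-1-ene | C/C=C(\OC/C=C(\C)CCC=C(C)C)O[Si](C)(C)C
F6 | step 1 | trimethylsilyl (2S*,3S*)-3-ethenyl-2,3,7-trimethyloct-6-enoate (racemic; the 2S,3S enantiomer is drawn) | C=C[C@](C)(CCC=C(C)C)[C@H](C)C(=O)O[Si](C)(C)C
F7 | step 1 | (2R,3R)-3-ethenyl-2,3,7-trimethyloct-6-enoic acid | C=C[C@@](C)(CCC=C(C)C)[C@@H](C)C(=O)O
F8 | step 1 | 1-phenylethylammonium (2S,3S)-3-ethenyl-2,3,7-trimethyloct-6-enoate (one amine enantiomer, its stereochemistry not shown) | C=C[C@](C)(CCC=C(C)C)[C@H](C)C(=O)[O-].CC([NH3+])c1ccccc1
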